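**Retrosynthetic overview**
1. The target comes from a C10‑OH‑directed epoxidation of C8=C9 (last step), PMB removal, and esterification of C6‑OH with angelic anhydride (fragment 3, C5, made from tiglic acid).
2. The C4 carbinol comes from i‑PrMgCl addition to a ring A ketone. C6‑OH and C5‑H come from conjugate borylation/oxidation of a bicyclic dienone.
3. Ring B and the quaternary C1 come from a divinylcyclopropane–cycloheptadiene rearrangement (C1–C10 bond). It follows a Negishi coupling (C5–C6 bond) of two C6 fragments: bromoenone (fragment 1) and an enantiopure iodocyclopropane (fragment 2).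
4. Fragment 2 comes from propargyl alcohol by carbomagnesiation/iodination, asymmetric Simmons–Smith reaction, oxidation, boryl olefination (reagent made from CH2Cl2) and C–O coupling.
5. Ring order: ring A (five‑membered, present in 3‑methylcyclopentenone), then the cyclopropane, then ring B (seven‑membered), then the epoxide.

Assumption: carotane numbering is used for locants (C1 = quaternary C–CH3, C4 = carbinol with i‑Pr, C5 = ring‑fusion CH, C6 = ester carbon, C8/C9 = epoxide, C10 = carbinol). β is the face of the C1 methyl, and the target is (1S,4R,5S,6S,8R,9S,10S). PMB = 4‑methoxybenzyl, Bpin = pinacolboryl.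

**Fragment 1**

Step 1
Reactants: 1 3-methylcyclopent-2-en-1-one
Product: 3 2-bromo-3-methylcyclopent-2-en-1-one, via dibromoketone 2 (not isolated)
Conditions: Br2, CH2Cl2, 0 °C; then Et3N, 0 °C to rt
Reagents that add atoms: bromine, BrBr
Why: Bromination–dehydrobromination: anti addition of Br2 to the enone and E1cB loss of HBr through the acidic α‑H leave the α‑bromoenone, in which no stereocentre remains.

**Olefination reagent (source of C10)**

Step 2
Reactants: 4 dichloromethane
Product: 7 2-(dichloromethyl)-4,4,5,5-tetramethyl-1,3,2-dioxaborolane, via dichloromethyllithium 5 (not isolated), via dichloromethylboronic acid 6 (not isolated)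
Conditions: n-BuLi, THF, −100 °C; B(OMe)3, −100 °C to rt; aq. HCl; then pinacol, MgSO4, CH2Cl2, rt
Reagents that add atoms: n-butyllithium, [Li]CCCC (Li of 5); trimethyl borate, COB(OC)OC; pinacol, CC(C)(O)C(C)(C)O
Why: Matteson-type borylation: the carbenoid anion of CH2Cl2 is trapped by the borate at low temperature and the boronic acid is esterified with pinacol; no stereocentre is formed.

**Fragment 2**

Step 3
Reactants: 8 prop-2-yn-1-ol
Product: 10 (Z)-3-iodo-2-methylprop-2-en-1-ol, via alkenylmagnesium alkoxide 9 (not isolated)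
Conditions: MeMgBr (2.5 equiv), CuI (10 mol %), THF/Et2O, −10 °C to rt; then I2, 0 °C; aq. NH4Cl
Reagents that add atoms: methylmagnesium bromide, C[Mg]Br; iodine, [I][I]
Why: Copper-catalysed anti carbomagnesiation of the propargylic alkoxide gives the chelated alkenylmagnesium with Mg cis to CH2O, and iodinolysis with retention fixes the Z geometry.

Step 4
Reactants: 10 (Z)-3-iodo-2-methylprop-2-en-1-ol
Product: 11 [(1R,2R)-2-iodo-1-methylcyclopropyl]methanol
Conditions: Et2Zn, CH2I2, DME, CH2Cl2, −10 °C; (4R,5R)-2-butyl-N,N,N',N'-tetramethyl-1,3,2-dioxaborolane-4,5-dicarboxamide (1.2 equiv), −10 °C to rt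
Reagents that add atoms: diiodomethane, C(I)I
Why: Charette asymmetric Simmons–Smith cyclopropanation: the zinc alkoxide bound to the chiral dioxaborolane receives CH2 on one alkene face (setting both stereocentres), and the syn addition keeps I and CH2OH cis.

Step 5
Reactants: 11 [(1R,2R)-2-iodo-1-methylcyclopropyl]methanol
Product: 12 (1R,2R)-2-iodo-1-methylcyclopropane-1-carbaldehyde
Conditions: Dess–Martin periodinane, CH2Cl2, 0 °C to rt
Reagents that add atoms: none
Why: Dess–Martin oxidation is neutral and mild, and the α‑carbon is quaternary, so nothing can epimerise.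

Step 6
Reactants: 12 (1R,2R)-2-iodo-1-methylcyclopropane-1-carbaldehyde; 7 2-(dichloromethyl)-4,4,5,5-tetramethyl-1,3,2-dioxaborolane
Product: 13 2-{(E)-2-[(1R,2R)-2-iodo-1-methylcyclopropyl]ethenyl}-4,4,5,5-tetramethyl-1,3,2-dioxaborolane
Conditions: CrCl2 (8 equiv), LiI (4 equiv), THF, rt
Reagents that add atoms: none
Why: Takai–Utimoto boryl olefination through a geminal dichromium reagent gives the E alkenylboronate selectively, and the strong cyclopropyl C–I bond is inert to CrCl2 without a nickel co-catalyst.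

Step 7
Reactants: 13 2-{(E)-2-[(1R,2R)-2-iodo-1-methylcyclopropyl]ethenyl}-4,4,5,5-tetramethyl-1,3,2-dioxaborolane
Product: 14 1-({(E)-2-[(1R,2R)-2-iodo-1-methylcyclopropyl]ethenyl}oxymethyl)-4-methoxybenzene
Conditions: 4-methoxybenzyl alcohol (5 equiv), Cu(OAc)2 (2 equiv), Et3N (4 equiv), 4 Å MS, CH2Cl2, rt
Reagents that add atoms: 4-methoxybenzyl alcohol, COc1ccc(CO)cc1
Why: Chan–Lam–Evans-type oxidative C–O coupling of an alkenylboronate with an alcohol proceeds with retention of alkene geometry and gives the pure E enol ether that later fixes C10.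

**Fragment 3**

Step 8
Reactants: 15 tiglic acid [(E)-2-methylbut-2-enoic acid]
Product: 16 rel-(2R,3S)-2,3-dibromo-2-methylbutanoic acid (racemic)
Conditions: Br2, CH2Cl2, 0 °C to rt
Reagents that add atoms: bromine, BrBr
Why: Electrophilic anti addition of bromine through the bromonium ion turns the E alkene into a single racemic diastereomer.

Step 9
Reactants: 16 rel-(2R,3S)-2,3-dibromo-2-methylbutanoic acid
Product: 17 (Z)-2-bromobut-2-ene
Conditions: Na2CO3, H2O, 60–70 °C, product distilled out
Reagents that add atoms: none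
Why: Grob-type decarboxylative anti elimination of carboxylate and C3 bromide is stereospecific, so anti addition followed by anti elimination gives only the Z bromide.

Step 10
Reactants: 17 (Z)-2-bromobut-2-ene
Product: 19 angelic acid [(Z)-2-methylbut-2-enoic acid], via alkenyllithium 18 (not isolated)
Conditions: t-BuLi (2.0 equiv), THF/Et2O, −78 °C; CO2; then 1 M HCl, 0 °C
Reagents that add atoms: tert-butyllithium, [Li]C(C)(C)C (Li of 18); carbon dioxide, O=C=O
Why: Halogen–lithium exchange and carboxylation both proceed with retention at the configurationally stable alkenyllithium and give geometrically pure angelic acid free of tiglic acid.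

Step 11
Reactants: 19 angelic acid (2 equiv)
Product: 20 angelic anhydride
Conditions: DCC (0.5 equiv), CH2Cl2, 0 °C to rt
Reagents that add atoms: none
Why: Carbodiimide dehydration forms the symmetrical anhydride under neutral conditions that do not isomerise the Z double bond.

**Union and endgame**

Step 12
Reactants: 14 1-({(E)-2-[(1R,2R)-2-iodo-1-methylcyclopropyl]ethenyl}oxymethyl)-4-methoxybenzene; 3 2-bromo-3-methylcyclopent-2-en-1-one
Product: 24 (3aS,4R)-4-[(4-methoxybenzyl)oxy]-3a,6-dimethyl-3,3a,4,7-tetrahydroazulen-1(2H)-one, via cyclopropyllithium 21 (not isolated), via cyclopropylzinc bromide 22 (not isolated), via cis-divinylcyclopropane 23 (not isolated)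
Conditions: t-BuLi (2.0 equiv), Et2O, −78 °C; ZnBr2, THF, −78 to 0 °C; 3, Pd2(dba)3 (2.5 mol %), SPhos (10 mol %), THF, 23–45 °C; filtration (SiO2/Et3N), then PhMe, 100 °C
Reagents that add atoms: tert-butyllithium, [Li]C(C)(C)C (Li of 21); zinc bromide, Br[Zn]Br (ZnBr of 22)
Why: Negishi coupling with retention at the configurationally stable cyclopropyl carbon places the two alkenyl groups cis, and the divinylcyclopropane–cycloheptadiene (Cope) rearrangement through the endo boat transition state then forms C1–C10, with the E enol ether and the ring alkene fixing CH3(C1) and O(C10) trans and the cyclopropane configuration being transferred to 1S,10R.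

Step 13
Reactants: 24 (3aS,4R)-4-[(4-methoxybenzyl)oxy]-3a,6-dimethyl-3,3a,4,7-tetrahydroazulen-1(2H)-one
Product: 26 (3aS,4R,8S,8aS)-8-hydroxy-4-[(4-methoxybenzyl)oxy]-3a,6-dimethyl-3,3a,4,7,8,8a-hexahydroazulen-1(2H)-one, via boryl ketone 25 (not isolated)
Conditions: B2pin2 (1.1 equiv), CuCl (5 mol %), DPEphos (5 mol %), NaOt-Bu (6 mol %), MeOH (2 equiv), THF, rt; then NaBO3·4H2O, THF/H2O, rt
Reagents that add atoms: bis(pinacolato)diboron, CC1(C)OB(OC1(C)C)B1OC(C)(C)C(C)(C)O1 (Bpin of 25); sodium perborate, [Na+].[Na+].O[B-]1(O)OO[B-](O)(O)OO1 (O at C6)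
Why: Copper-catalysed conjugate borylation and stereoretentive C–B oxidation: only the enone alkene is electrophilic, Cu–Bpin adds to C6 from the convex α face opposite the angular methyl (6S), and MeOH protonates the enolate on the same face to give the trans ring fusion (5S).

Step 14
Reactants: 26 (3aS,4R,8S,8aS)-8-hydroxy-4-[(4-methoxybenzyl)oxy]-3a,6-dimethyl-3,3a,4,7,8,8a-hexahydroazulen-1(2H)-one
Product: 27 (1R,3aS,4R,8S,8aS)-1-isopropyl-4-[(4-methoxybenzyl)oxy]-3a,6-dimethyl-1,2,3,3a,4,7,8,8a-octahydroazulene-1,8-diol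
Conditions: i-PrMgCl (4 equiv), LaCl3·2LiCl (1.5 equiv), THF, −20 to 0 °C; aq. NH4Cl
Reagents that add atoms: isopropylmagnesium chloride, CC(C)[Mg]Cl
Why: Lanthanide-assisted Grignard 1,2-addition: LaCl3·2LiCl suppresses enolisation and β‑hydride reduction, and the nucleophile attacks the C4 carbonyl from the α face (side of H5, opposite the angular methyl), setting 4R with OH β and i‑Pr α.

Step 15
Reactants: 27 (1R,3aS,4R,8S,8aS)-1-isopropyl-4-[(4-methoxybenzyl)oxy]-3a,6-dimethyl-1,2,3,3a,4,7,8,8a-octahydroazulene-1,8-diol; 20 angelic anhydride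
Product: 28 (1R,3aS,4R,8S,8aS)-1-hydroxy-1-isopropyl-4-[(4-methoxybenzyl)oxy]-3a,6-dimethyl-1,2,3,3a,4,7,8,8a-octahydroazulen-8-yl (Z)-2-methylbut-2-enoate
Conditions: LiHMDS (1.1 equiv), THF, −20 °C; 20 (1.3 equiv), −20 to 0 °C; aq. NH4Cl
Reagents that add atoms: none
Why: Acylation of the lithium alkoxide with the anhydride is fast at low temperature, so the angelate does not isomerise to the tiglate; only the secondary C6 alkoxide reacts because C4‑OH is tertiary and C10‑O is protected.

Step 16
Reactants: 28 (1R,3aS,4R,8S,8aS)-1-hydroxy-1-isopropyl-4-[(4-methoxybenzyl)oxy]-3a,6-dimethyl-1,2,3,3a,4,7,8,8a-octahydroazulen-8-yl (Z)-2-methylbut-2-enoate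
Product: 29 (1R,3aS,4R,8S,8aS)-1,4-dihydroxy-1-isopropyl-3a,6-dimethyl-1,2,3,3a,4,7,8,8a-octahydroazulen-8-yl (Z)-2-methylbut-2-enoate
Conditions: DDQ (1.3 equiv), CH2Cl2/pH 7 buffer (10:1), 0 °C
Reagents that add atoms: none
Why: Oxidative PMB cleavage by hydride abstraction from the electron-rich benzylic position leaves the ester, the alkenes and all stereocentres untouched.

Step 17
Reactants: 29 (1R,3aS,4R,8S,8aS)-1,4-dihydroxy-1-isopropyl-3a,6-dimethyl-1,2,3,3a,4,7,8,8a-octahydroazulen-8-yl (Z)-2-methylbut-2-enoate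
Product: 30 target
Conditions: VO(acac)2 (5 mol %), t-BuOOH (1.5 equiv, decane), CH2Cl2, 0 °C
Reagents that add atoms: tert-butyl hydroperoxide, CC(C)(C)OO
Why: Hydroxyl-directed vanadium-catalysed (Sharpless–Michaelson) epoxidation delivers oxygen to C8=C9 on the face of the allylic C10‑OH (α), setting 8R,9S, while the electron-poor angelate alkene is inert.

**Compound list**
1 | 3-methylcyclopent-2-en-1-one | CC1=CC(=O)CC1 | starting material
2 | trans-2,3-dibromo-3-methylcyclopentan-1-one (racemic, one enantiomer drawn) | C[C@@]1(Br)CCC(=O)[C@H]1Br | intermediate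
3 | 2-bromo-3-methylcyclopent-2-en-1-one (fragment 1) | CC1=C(Br)C(=O)CC1 | intermediate
4 | dichloromethane | ClCCl | starting material
5 | (dichloromethyl)lithium | [Li]C(Cl)Cl | intermediate
6 | (dichloromethyl)boronic acid | OB(O)C(Cl)Cl | intermediate
7 | 2-(dichloromethyl)-4,4,5,5-tetramethyl-1,3,2-dioxaborolane | ClC(Cl)B1OC(C)(C)C(C)(C)O1 | intermediate
8 | prop-2-yn-1-ol | C#CCO | starting material
9 | bromomagnesium (Z)-3-(bromomagnesio)-2-methylprop-2-en-1-olate | Br[Mg]/C=C(/C)CO[Mg]Br | intermediate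
10 | (Z)-3-iodo-2-methylprop-2-en-1-ol | I/C=C(/C)CO | intermediate
11 | [(1R,2R)-2-iodo-1-methylcyclopropyl]methanol (I and CH2OH cis) | I[C@@H]1C[C@]1(C)CO | intermediate
12 | (1R,2R)-2-iodo-1-methylcyclopropane-1-carbaldehyde | I[C@@H]1C[C@]1(C)C=O | intermediate
13 | 2-{(E)-2-[(1R,2R)-2-iodo-1-methylcyclopropyl]ethenyl}-4,4,5,5-tetramethyl-1,3,2-dioxaborolane | I[C@@H]1C[C@]1(C)/C=C/B1OC(C)(C)C(C)(C)O1 | intermediate
14 | 1-({(E)-2-[(1R,2R)-2-iodo-1-methylcyclopropyl]ethenyl}oxymethyl)-4-methoxybenzene (fragment 2) | I[C@@H]1C[C@]1(C)/C=C/OCc1ccc(OC)cc1 | intermediate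
15 | tiglic acid | C/C=C(\C)C(=O)O | starting material
16 | rel-(2R,3S)-2,3-dibromo-2-methylbutanoic acid (racemic, one enantiomer drawn) | C[C@@H](Br)[C@@](C)(Br)C(=O)O | intermediate
17 | (Z)-2-bromobut-2-ene | C/C=C(/C)Br | intermediate
18 | 2-lithiobut-2-ene, methyl groups trans (geometry of 17 retained) | C/C=C(/C)[Li] | intermediate
19 | angelic acid | C/C=C(/C)C(=O)O | intermediate
20 | angelic anhydride (fragment 3) | C/C=C(/C)C(=O)OC(=O)/C(C)=C\C | intermediate
21 | cyclopropyllithium from 14 (Li in place of I, configuration retained) | [Li][C@@H]1C[C@]1(C)/C=C/OCc1ccc(OC)cc1 | intermediate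
22 | cyclopropylzinc bromide from 21 (configuration retained) | Br[Zn][C@@H]1C[C@]1(C)/C=C/OCc1ccc(OC)cc1 | intermediate
23 | 3-methyl-2-{(1R,2S)-2-methyl-2-[(E)-2-(4-methoxybenzyloxy)ethenyl]cyclopropyl}cyclopent-2-en-1-one (alkenyl groups cis) | CC1=C(C(=O)CC1)[C@@H]1C[C@]1(C)/C=C/OCc1ccc(OC)cc1 | intermediate
24 | (3aS,4R)-4-[(4-methoxybenzyl)oxy]-3a,6-dimethyl-3,3a,4,7-tetrahydroazulen-1(2H)-one (C4 ketone, C5=C6, C8=C9, 10α‑OPMB) | O=C1CC[C@@]2(C)C1=CCC(C)=C[C@H]2OCc1ccc(OC)cc1 | intermediate
25 | 6α‑Bpin ketone (configuration as in 26, Bpin in place of OH) | O=C1CC[C@@]2(C)[C@H]1[C@@H](B1OC(C)(C)C(C)(C)O1)CC(C)=C[C@H]2OCc1ccc(OC)cc1 | intermediate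
26 | (3aS,4R,8S,8aS)-8-hydroxy-4-[(4-methoxybenzyl)oxy]-3a,6-dimethyl-3,3a,4,7,8,8a-hexahydroazulen-1(2H)-one | O=C1CC[C@@]2(C)[C@H]1[C@@H](O)CC(C)=C[C@H]2OCc1ccc(OC)cc1 | intermediate
27 | (1R,3aS,4R,8S,8aS)-1-isopropyl-4-[(4-methoxybenzyl)oxy]-3a,6-dimethyl-1,2,3,3a,4,7,8,8a-octahydroazulene-1,8-diol | CC(C)[C@]1(O)CC[C@@]2(C)[C@H]1[C@@H](O)CC(C)=C[C@H]2OCc1ccc(OC)cc1 | intermediate
28 | 6‑O‑angeloyl‑10‑O‑PMB derivative of 27 (name as in step 15) | C/C=C(/C)C(=O)O[C@H]1CC(C)=C[C@@H](OCc2ccc(OC)cc2)[C@@]2(C)CC[C@@](O)(C(C)C)[C@H]12 | intermediate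
29 | 4β,10α‑diol 6α‑angelate with C8=C9 (name as in step 16) | C/C=C(/C)C(=O)O[C@H]1CC(C)=C[C@@H](O)[C@@]2(C)CC[C@@](O)(C(C)C)[C@H]12 | intermediate
30 | target | C/C=C(/C)C(=O)O[C@H]1C[C@@]2(C)O[C@H]2[C@@H](O)[C@@]2(C)CC[C@@](O)(C(C)C)[C@H]12 | target

**Totals**
Total step count: 17.
Longest linear sequence: 11 steps (8 → 10 → 11 → 12 → 13 → 14 → 24 → 26 → 27 → 28 → 29 → 30; steps 3–7 and 12–17).

**Three steps most likely to fail**

Step 12 (hindered cyclopropyl–alkenyl coupling next to a quaternary carbon, then a Cope rearrangement that builds quaternary C1).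
- This fallback makes the C5–C6 bond as an easier sp2–sp2 coupling and builds the cyclopropane afterwards. It sets out from 9 (with 3) and comes back at 24.
- The alkenylmagnesium 9 is transmetalated with ZnBr2 and coupled with 3 (Pd2(dba)3/SPhos) to give 2-[(Z)-3-hydroxy-2-methylprop-1-enyl]-3-methylcyclopent-2-en-1-one F1.
- Hydroxyl-directed asymmetric Simmons–Smith cyclopropanation with the same dioxaborolane, which ignores the electron-poor enone alkene, gives the cyclopropylcarbinol F2.
- Dess–Martin oxidation gives the cyclopropanecarbaldehyde F3.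
- Olefination with 7/CrCl2/LiI gives the cis-divinylcyclopropane boronate F4.
- On warming, F4 rearranges to the bicyclic allylboronate F5.
- NaBO3 oxidises the C–B bond with retention to the 10α‑hydroxy dienone F6.
- PMB trichloroacetimidate with catalytic La(OTf)3 converts F6 into 24.

Step 13 (possible base-induced drift of the skipped diene into conjugation, and uncertain face of protonation at C5).
- This fallback brings in the oxygen as a nucleophilic peroxide and sets C5 by a low-temperature enolate quench. It sets out from 24 and comes back at 26.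
- Weitz–Scheffer epoxidation (t-BuOOH, DBU, CH2Cl2) from the α face gives the 5α,6α-epoxy ketone F7.
- SmI2 in THF/MeOH at −78 °C cleaves the Cα–O bond. The samarium enolate is protonated kinetically opposite the angular methyl to give 26, with the C6–O bond unchanged.

Step 14 (enolisation, reduction or retro-aldol instead of addition of the bulky secondary Grignard reagent).
- This fallback uses a smaller sp2 nucleophile without β‑hydrogens and saturates it afterwards. It sets out from 26 and comes back at 27.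
- Isopropenylmagnesium bromide with CeCl3 (THF, −78 °C) adds from the α face to give the isopropenyl carbinol F8.
- H2 with RhCl(PPh3)3 in benzene reduces only the 1,1-disubstituted alkene and leaves the trisubstituted C8=C9 and the PMB ether intact, giving 27.

**Further compounds**
F1 | step 12 | 2-[(Z)-3-hydroxy-2-methylprop-1-enyl]-3-methylcyclopent-2-en-1-one | CC1=C(C(=O)CC1)/C=C(/C)CO
F2 | step 12 | 2-[2-(hydroxymethyl)-2-methylcyclopropyl]-3-methylcyclopent-2-en-1-one (enone and CH2OH cis, configuration as in 23) | CC1=C(C(=O)CC1)[C@@H]1C[C@]1(C)CO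
F3 | step 12 | 1-methyl-2-(2-methyl-5-oxocyclopent-1-enyl)cyclopropane-1-carbaldehyde (configuration as in 23) | CC1=C(C(=O)CC1)[C@@H]1C[C@]1(C)C=O
F4 | step 12 | cis-divinylcyclopropane with an (E)-2-(pinacolboryl)ethenyl group in place of the enol ether of 23 | CC1=C(C(=O)CC1)[C@@H]1C[C@]1(C)/C=C/B1OC(C)(C)C(C)(C)O1
F5 | step 12 | 10α-(pinacolboryl) analogue of dienone 24 | O=C1CC[C@@]2(C)C1=CCC(C)=C[C@H]2B1OC(C)(C)C(C)(C)O1
F6 | step 12 | 10α-hydroxy analogue of dienone 24 | O=C1CC[C@@]2(C)C1=CCC(C)=C[C@H]2O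
F7 | step 13 | 5α,6α-epoxide of dienone 24 | O=C1CC[C@@]2(C)[C@]13O[C@H]3CC(C)=C[C@H]2OCc1ccc(OC)cc1
F8 | step 14 | isopropenyl analogue of diol 27 | C=C(C)[C@]1(O)CC[C@@]2(C)[C@H]1[C@@H](O)CC(C)=C[C@H]2OCc1ccc(OC)cc1
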